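**Plan**

- Locants used throughout: ring C1 (CHOAc), C2 (CH2), C3 (CHBr), C4 (CMe2), C5 (=CH), C6 (=C); side chain C7 (CHBr), C8 (CH2Cl).
- Retrosynthesis: both C–Br bonds go back to carbinols (substitution with inversion), C8–Cl to an acetyl methyl, and C1–OAc to a ring ketone. The ring bond C2–C3 is then cut as an aldol bond and C5=C6 as a Knoevenagel alkene, leaving acetylacetone and a 2,2-dimethylmalonaldehyde equivalent made from neopentyl glycol.
- Enabling feature: C6 carries two heteroatom-bearing carbons, ring C1 and side-chain C7, which can both be acetyl carbons of one acetylacetone unit. C3 lies β to C1 across C2, and the quaternary C4 keeps a C3 aldehyde from enolising.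
- Forward order: aldehyde arm (C3–C5), Knoevenagel to C5=C6, release of the C3 aldehyde, amine-catalysed closure of the only ring at C2–C3, then reduction, acetylation and the three halogenations.
- Stereochemistry: C3 from the D-proline aldol ((R)-carbinol, later inverted to the (S)-bromide); C1 from hydroxyl-directed anti reduction; C7 from (S)-CBS reduction ((S)-carbinol, inverted to the (R)-bromide).

Key step: step 6

Remark: the target is read as (1R,5S)-5-bromo-2-[(1R)-1-bromo-2-chloroethyl]-4,4-dimethylcyclohex-2-en-1-yl acetate, in which the C1 acetoxy and C3 bromo groups are cis on the ring.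

**Route**

Step 1
Reactants: 1 2,2-dimethylpropane-1,3-diol (neopentyl glycol)
Product: 2 3-[(tert-butyldimethylsilyl)oxy]-2,2-dimethylpropan-1-ol
Conditions: NaH (1.0 equiv), THF, 0 °C→rt; then TBSCl (1.0 equiv), rt
Reagents that add atoms: tert-butyldimethylsilyl chloride, CC(C)(C)[Si](C)(C)Cl
Why: O-silylation of the sparingly soluble monosodium alkoxide of a symmetric diol (McDougal monosilylation) should stop after one silyl ether, because the mono-salt reacts as it dissolves and no second alkoxide is present.

Step 2
Reactants: 2 3-[(tert-butyldimethylsilyl)oxy]-2,2-dimethylpropan-1-ol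
Product: 3 3-[(tert-butyldimethylsilyl)oxy]-2,2-dimethylpropanal
Conditions: (COCl)2, DMSO, CH2Cl2, −78 °C; then Et3N, −78 °C→rt
Reagents that add atoms: none
Why: Swern oxidation turns the neopentylic primary alcohol into a non-enolisable aldehyde without over-oxidation and leaves the silyl ether untouched.

Step 3
Reactants: 3 3-[(tert-butyldimethylsilyl)oxy]-2,2-dimethylpropanal; 4 pentane-2,4-dione (acetylacetone)
Product: 5 3-{3-[(tert-butyldimethylsilyl)oxy]-2,2-dimethylpropylidene}pentane-2,4-dione
Conditions: TiCl4, pyridine, THF, 0 °C→rt
Reagents that add atoms: none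
Why: Knoevenagel condensation in its TiCl4–pyridine (Lehnert) form is the standard way to condense hindered α-quaternary aldehydes with 1,3-dicarbonyl compounds; the two identical acetyl groups exclude alkene isomers and the absence of γ-hydrogens excludes deconjugation.

Step 4
Reactants: 5 3-{3-[(tert-butyldimethylsilyl)oxy]-2,2-dimethylpropylidene}pentane-2,4-dione
Product: 6 3-(3-hydroxy-2,2-dimethylpropylidene)pentane-2,4-dione
Conditions: HF·pyridine, pyridine, THF, 0 °C→rt
Reagents that add atoms: none
Why: Fluoride-mediated desilylation under buffered, weakly acidic conditions frees the primary alcohol without exposing the alkylidene diketone to a basic alkoxide or to naked fluoride.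

Step 5
Reactants: 6 3-(3-hydroxy-2,2-dimethylpropylidene)pentane-2,4-dione
Product: 7 3-(2,2-dimethyl-3-oxopropylidene)pentane-2,4-dione
Conditions: Dess–Martin periodinane, CH2Cl2, 0 °C→rt
Reagents that add atoms: none
Why: Dess–Martin oxidation is neutral and fast for neopentylic primary alcohols, the new aldehyde has no α-hydrogen to lose, and any ring-chain hemiketal form of 6 drains through the open hydroxy form.

Step 6
Reactants: 7 3-(2,2-dimethyl-3-oxopropylidene)pentane-2,4-dione
Product: 8 (5R)-2-acetyl-5-hydroxy-4,4-dimethylcyclohex-2-en-1-one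
Conditions: D-proline (20 mol%), DMSO, rt
Reagents that add atoms: none
Why: D-Proline condenses reversibly with either acetyl group, but only the enamine of the acetyl cis to the aldehyde arm can reach the formyl carbon, so C2 adds to C3 and hydrolysis of the resulting iminium ion returns the catalyst (enamine-mediated intramolecular aldol addition). The closest known reaction type is the proline-catalysed cyclisation of 1,5-dicarbonyl compounds of the Hajos–Parrish kind, here with a methyl ketone donor and an aldehyde acceptor. The six-membered ring closes in a 6-(enolendo)-exo-trig mode, since both enamine carbons C1 and C2 become ring atoms while the aldehyde C=O stays exocyclic. C3 is set by the catalyst: in the anti-enamine half-chair the carboxylic acid hydrogen-bonds to the aldehyde oxygen, which with D-proline presents the Re face of C3 to C2 and should give the (R)-carbinol, the mirror image of the sense L-proline shows in the Hajos–Parrish closure. The step needs aldol addition to win over amine conjugate addition, retro-Knoevenagel cleavage and dehydration; the quaternary C4 shields C5, makes the aldehyde non-enolisable and blocks elimination toward C4, and the mild conditions should spare the β-hydroxy ketone from loss of water across C2–C3. Alkene geometry is irrelevant because the two acyl groups on C6 are identical until the ring forms, the cis one becoming C1/C2 and the other C7/C8.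

Step 7
Reactants: 8 (5R)-2-acetyl-5-hydroxy-4,4-dimethylcyclohex-2-en-1-one
Product: 9 1-[(4R,6R)-4,6-dihydroxy-3,3-dimethylcyclohex-1-en-1-yl]ethan-1-one
Conditions: Me4NBH(OAc)3, MeCN/AcOH (1:1), −30 °C
Reagents that add atoms: none
Why: In the Evans–Saksena reduction the C3 hydroxyl exchanges onto boron and hydride is delivered internally to the β-carbonyl C1 on the face of the C3–O bond, which should give the trans (1,3-anti) diol with C1 (R), while the C7 ketone, lacking a hydroxyl in reach, is not reduced by triacetoxyborohydride.

Step 8
Reactants: 9 1-[(4R,6R)-4,6-dihydroxy-3,3-dimethylcyclohex-1-en-1-yl]ethan-1-one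
Product: 10 (1R,5R)-2-acetyl-5-hydroxy-4,4-dimethylcyclohex-2-en-1-yl acetate
Conditions: Ac2O (1.05 equiv), pyridine, CH2Cl2, −20→0 °C
Reagents that add atoms: acetic anhydride, CC(=O)OC(C)=O
Why: Kinetically controlled O-acylation should take the allylic C1 hydroxyl, which is flanked by a planar sp2 carbon, ahead of the neopentylic C3 hydroxyl next to the gem-dimethyl carbon when one equivalent of anhydride is used without an acyl-transfer catalyst.

Step 9
Reactants: 10 (1R,5R)-2-acetyl-5-hydroxy-4,4-dimethylcyclohex-2-en-1-yl acetate
Product: 11 (1R,5S)-2-acetyl-5-bromo-4,4-dimethylcyclohex-2-en-1-yl acetate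
Conditions: CBr4, PPh3, toluene, 60 °C
Reagents that add atoms: carbon tetrabromide, BrC(Br)(Br)Br
Why: In the Appel reaction bromide displaces the C3 alkoxyphosphonium group by SN2 with inversion ((R)-carbinol to (S)-bromide, now cis to the C1 acetate); warming compensates for the adjacent quaternary C4, and the same gem-dimethyl group shields the enone carbon C5 from phosphine addition.

Step 10
Reactants: 11 (1R,5S)-2-acetyl-5-bromo-4,4-dimethylcyclohex-2-en-1-yl acetate
Product: 13 (1R,5S)-5-bromo-2-(chloroacetyl)-4,4-dimethylcyclohex-2-en-1-yl acetate, via silyl dienol ether 12 (not isolated)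
Conditions: TMSOTf, i-Pr2NEt, CH2Cl2, −20→0 °C; then NCS, THF, 0 °C→rt
Reagents that add atoms: N-chlorosuccinimide, O=C1CCC(=O)N1Cl; trimethylsilyl triflate, C[Si](C)(C)OS(=O)(=O)C(F)(F)F (its silyl group is carried by 12 only)
Why: Soft enolisation can only occur toward C8 because C6 bears no hydrogen, and electrophilic chlorination of the resulting 2-silyloxydiene at its terminal carbon (α-halogenation of a silyl enol ether) gives the chloromethyl ketone, while the non-basic conditions avoid enolate acyl transfer from the neighbouring C1 acetate.

Step 11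
Reactants: 13 (1R,5S)-5-bromo-2-(chloroacetyl)-4,4-dimethylcyclohex-2-en-1-yl acetate
Product: 14 (1R,5S)-5-bromo-2-[(1S)-2-chloro-1-hydroxyethyl]-4,4-dimethylcyclohex-2-en-1-yl acetate
Conditions: (S)-Me-CBS oxazaborolidine ((S)-1-methyl-3,3-diphenyltetrahydro-1H,3H-pyrrolo[1,2-c][1,3,2]oxazaborole, 15 mol%), BH3·SMe2, THF, −20 °C
Reagents that add atoms: none
Why: In the Corey–Bakshi–Shibata reduction the α-branched cyclohexenyl group acts as the large and CH2Cl as the small ketone substituent, so the (S)-catalyst should deliver hydride in the sense known for α-chloroacetophenone and give the (S)-chlorohydrin at C7 under catalyst control, with 1,2-reduction outpacing hydroboration of the trisubstituted alkene.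

Step 12
Reactants: 14 (1R,5S)-5-bromo-2-[(1S)-2-chloro-1-hydroxyethyl]-4,4-dimethylcyclohex-2-en-1-yl acetate
Product: 15 (1R,5S)-5-bromo-2-[(1R)-1-bromo-2-chloroethyl]-4,4-dimethylcyclohex-2-en-1-yl acetate
Conditions: CBr4, PPh3, CH2Cl2, 0 °C
Reagents that add atoms: carbon tetrabromide, BrC(Br)(Br)Br
Why: Appel bromination of the allylic carbinol proceeds by SN2 with inversion to the (R)-bromide at C7; the SN2′ path at C5 is blocked by the neighbouring quaternary C4, ionisation is disfavoured by the β-chloro substituent, and low temperature with short contact should limit bromide exchange at the allylic centre.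

**Compound list**

1 | 2,2-dimethylpropane-1,3-diol (neopentyl glycol) | OCC(C)(C)CO | starting material
2 | 3-[(tert-butyldimethylsilyl)oxy]-2,2-dimethylpropan-1-ol | CC(C)(C)[Si](C)(C)OCC(C)(C)CO | intermediate
3 | 3-[(tert-butyldimethylsilyl)oxy]-2,2-dimethylpropanal | CC(C)(C)[Si](C)(C)OCC(C)(C)C=O | intermediate
4 | pentane-2,4-dione (acetylacetone) | CC(=O)CC(C)=O | starting material
5 | 3-{3-[(tert-butyldimethylsilyl)oxy]-2,2-dimethylpropylidene}pentane-2,4-dione | CC(=O)C(=CC(C)(C)CO[Si](C)(C)C(C)(C)C)C(C)=O | intermediate
6 | 3-(3-hydroxy-2,2-dimethylpropylidene)pentane-2,4-dione | CC(=O)C(=CC(C)(C)CO)C(C)=O | intermediate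
7 | 3-(2,2-dimethyl-3-oxopropylidene)pentane-2,4-dione | CC(=O)C(=CC(C)(C)C=O)C(C)=O | intermediate
8 | (5R)-2-acetyl-5-hydroxy-4,4-dimethylcyclohex-2-en-1-one | CC(=O)C1=CC(C)(C)[C@H](O)CC1=O | intermediate
9 | 1-[(4R,6R)-4,6-dihydroxy-3,3-dimethylcyclohex-1-en-1-yl]ethan-1-one | O[C@@H]1C[C@@H](O)C(C)(C)C=C1C(C)=O | intermediate
10 | (1R,5R)-2-acetyl-5-hydroxy-4,4-dimethylcyclohex-2-en-1-yl acetate | CC(=O)O[C@@H]1C[C@@H](O)C(C)(C)C=C1C(C)=O | intermediate
11 | (1R,5S)-2-acetyl-5-bromo-4,4-dimethylcyclohex-2-en-1-yl acetate | CC(=O)O[C@@H]1C[C@H](Br)C(C)(C)C=C1C(C)=O | intermediate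
12 | (1R,5S)-5-bromo-4,4-dimethyl-2-{1-[(trimethylsilyl)oxy]ethenyl}cyclohex-2-en-1-yl acetate | CC(=O)O[C@@H]1C[C@H](Br)C(C)(C)C=C1C(=C)O[Si](C)(C)C | intermediate (not isolated)
13 | (1R,5S)-5-bromo-2-(chloroacetyl)-4,4-dimethylcyclohex-2-en-1-yl acetate | CC(=O)O[C@@H]1C[C@H](Br)C(C)(C)C=C1C(=O)CCl | intermediate
14 | (1R,5S)-5-bromo-2-[(1S)-2-chloro-1-hydroxyethyl]-4,4-dimethylcyclohex-2-en-1-yl acetate | CC(=O)O[C@@H]1C[C@H](Br)C(C)(C)C=C1[C@H](O)CCl | intermediate
15 | (1R,5S)-5-bromo-2-[(1R)-1-bromo-2-chloroethyl]-4,4-dimethylcyclohex-2-en-1-yl acetate | CC(=O)O[C@@H]1C[C@H](Br)C(C)(C)C=C1[C@@H](Br)CCl | target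

**Step count and risks**

Total step count: 12. Longest linear sequence: 12 steps (1 to 15); acetylacetone 4 enters in step 3.

Steps most likely to fail:

Step 6. Enamine formation at the hindered, cross-conjugated acetyl group may be slow while the catalyst rests on the aldehyde, or enantioface discrimination at C3 may be insufficient. The fallback takes stereochemistry from an enzyme instead of the ring closure. Setting out from 7, the ring would be closed with achiral pyrrolidinium acetate (pyrrolidine, AcOH, THF, rt) to racemic 2-acetyl-5-hydroxy-4,4-dimethylcyclohex-2-en-1-one F1. Directed reduction as in step 7 would give the racemic trans-diol F2. Transesterification with vinyl acetate catalysed by Burkholderia cepacia lipase (MTBE, rt) should then, following Kazlauskas's rule, acetylate only the (R)-configured allylic C1 carbinol of the (4R,6R)-enantiomer, leaving the (4S,6S)-diol F3 behind. This resolves the racemate and selects the site in one operation, at the cost of at most half of the material, and the route is rejoined at 10.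

Step 9. Substitution at the neopentylic C3 may be too slow, so that elimination toward C2, methyl migration from C4 or participation of the C1 acetate (retention at C3) take over within the oxyphosphonium ion pair. The fallback separates activation from displacement. Setting out from 10, the C3 hydroxyl would be converted with ClCH2SO2Cl and pyridine (CH2Cl2, 0 °C) into the isolable chloromethanesulfonate (1R,5R)-2-acetyl-5-{[(chloromethyl)sulfonyl]oxy}-4,4-dimethylcyclohex-2-en-1-yl acetate F4. This nucleofuge is used for hindered secondary carbinols where mesylates fail. Displacement with excess LiBr in DMF at 50 °C, a bromide-rich and non-acidic medium, should then give the inverted bromide, and the route is rejoined at 11.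

Step 8. Discrimination between the two secondary hydroxyls may be poor, giving mixtures of regioisomeric mono- and diacetates. The fallback replaces rate-based acylation by a substitution that only the allylic carbinol can undergo. Setting out from 8, chelation-controlled syn reduction (Et2BOMe, NaBH4, THF/MeOH, −78 °C; Narasaka–Prasad) would give the cis-diol 1-[(4R,6S)-4,6-dihydroxy-3,3-dimethylcyclohex-1-en-1-yl]ethan-1-one F5. Mitsunobu esterification with acetic acid (PPh3, DIAD, THF, 0 °C) should then engage the allylic C1 carbinol alone, the neopentylic C3 carbinol being inert under these conditions, and invert it to the (1R)-acetate; the route is rejoined at 10.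

**Further compounds**

F1 | step 6 | racemic 2-acetyl-5-hydroxy-4,4-dimethylcyclohex-2-en-1-one | CC(=O)C1=CC(C)(C)[C@H](O)CC1=O.CC(=O)C1=CC(C)(C)[C@@H](O)CC1=O
F2 | step 6 | racemic trans-1-(4,6-dihydroxy-3,3-dimethylcyclohex-1-en-1-yl)ethan-1-one, (4R,6R) and (4S,6S) | O[C@@H]1C[C@@H](O)C(C)(C)C=C1C(C)=O.O[C@H]1C[C@H](O)C(C)(C)C=C1C(C)=O
F3 | step 6 | 1-[(4S,6S)-4,6-dihydroxy-3,3-dimethylcyclohex-1-en-1-yl]ethan-1-one | O[C@H]1C[C@H](O)C(C)(C)C=C1C(C)=O
F4 | step 9 | (1R,5R)-2-acetyl-5-{[(chloromethyl)sulfonyl]oxy}-4,4-dimethylcyclohex-2-en-1-yl acetate | CC(=O)O[C@@H]1C[C@@H](OS(=O)(=O)CCl)C(C)(C)C=C1C(C)=O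
F5 | step 8 | 1-[(4R,6S)-4,6-dihydroxy-3,3-dimethylcyclohex-1-en-1-yl]ethan-1-one | O[C@H]1C[C@@H](O)C(C)(C)C=C1C(C)=O
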